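**Plan**

- Cuts, in retrosynthetic order: the C16 formate and the silyl ethers; C8–C17 (reductive carbonylation of a Δ7 enol triflate, back to a C8 ketone); C12–C13 (Negishi coupling); C6–C7 of ring B (retro-aldol to a monocyclic 1,5-keto aldehyde); C9–C10 (retro-oxy-Cope to a 1,5-dien-3-ol made from β-cyclocitral).
- Forward: ring A is bought as β-cyclocitral (C1–C6, C10, C18–C20). Allylboration and cross-metathesis build the dienol, the anionic oxy-Cope forges C9–C10, a Wacker oxidation makes C7 a ketone methyl group, and the aldol closes ring B. The side chain, C17 and the formate follow.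
- Stereochemistry: C6 is set (R) by reagent-controlled allylboration and relayed to C10 and C9 through the chair oxy-Cope of the (E)-alkene; C5 by axial protonation; C6 is re-made as the equatorial alcohol in the aldol; the C13=C14 geometry comes from anti hydroiodination and a stereoretentive coupling.
- Enabling feature: in ring B the C6 carbinol is 1,3 to C8, the carbon that bears the formyl group. With C8 read as a ketone, O–C6/C7/C8 is an aldol retron in which C7 is a ketone methyl group and C6 is the formyl carbon that β-cyclocitral already carries on C5. C5 and C9 flank the two carbonyl groups of the open form and are enolisable, so the closure can settle ring B around the fixed quaternary C10.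

Key step: step 5

Remark: atoms are numbered as in the labdane skeleton (ring A: C1–C5 and C10; ring B: C5–C10; side chain C11–C16; C17 the formyl carbon on C8; C18–C20 the methyl groups); the target is 5R,6R,9S,10S.

Assumption: the B-allyldiisopinocampheylborane made from (−)-α-pinene is taken to add to the face of 1 that gives the (1R)-alcohol, as it does with other aldehydes bearing a branched or sp2 substituent; if the sense were opposite, the reagent of the other pinene series would be used and nothing else changes.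

**Route**

Step 1
Reactants: 1 β-cyclocitral (2,6,6-trimethylcyclohex-1-ene-1-carbaldehyde)
Product: 3 (1R)-1-(2,6,6-trimethylcyclohex-1-en-1-yl)but-3-en-1-ol, via borinate ester 2 (not isolated)
Conditions: B-allyldiisopinocampheylborane from (−)-α-pinene, Et2O, −78 °C to rt; then NaOH, H2O2
Reagents that add atoms: B-allyldiisopinocampheylborane of the (−)-α-pinene series, C=CCB([C@H]1C[C@H]2C[C@@H]([C@@H]1C)C2(C)C)[C@H]1C[C@H]2C[C@@H]([C@@H]1C)C2(C)C
Why: Brown asymmetric allylboration, in which the allyl group is delivered through a closed six-membered chair transition state whose isopinocampheyl ligands differentiate the two faces of the hindered aldehyde, should set C6 as (R) with high enantiomeric enrichment, and the parent allyl group cannot give regioisomers.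

Step 2
Reactants: 3 (1R)-1-(2,6,6-trimethylcyclohex-1-en-1-yl)but-3-en-1-ol; 4 tert-butyl(but-3-en-1-yloxy)dimethylsilane
Product: 5 (1R,3E)-6-{[tert-butyl(dimethyl)silyl]oxy}-1-(2,6,6-trimethylcyclohex-1-en-1-yl)hex-3-en-1-ol
Conditions: second-generation Hoveyda–Grubbs catalyst (5 mol %), 4 (3 equiv), CH2Cl2, 40 °C
Reagents that add atoms: none
Why: Olefin cross-metathesis between two unhindered terminal alkenes, with the tetrasubstituted ring alkene inert and the excess of 4 driving 3 to the heterodimer, should attach C9, C11 and C12 and favour the (E)-alkene on thermodynamic grounds.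

Step 3
Reactants: 5 (1R,3E)-6-{[tert-butyl(dimethyl)silyl]oxy}-1-(2,6,6-trimethylcyclohex-1-en-1-yl)hex-3-en-1-ol
Product: 8 (1R,2S)-2-[(3R)-5-{[tert-butyl(dimethyl)silyl]oxy}pent-1-en-3-yl]-2,6,6-trimethylcyclohexane-1-carbaldehyde, via potassium alkoxide 6 (not isolated), via potassium enolate 7 (not isolated)
Conditions: KH, 18-crown-6, THF, 0 °C to 40 °C; then AcOH in THF, −78 °C
Reagents that add atoms: none
Why: Anionic oxy-Cope ([3,3]-sigmatropic) rearrangement accelerated by the crown-separated potassium alkoxide, in which a chair transition state with the oxyanion equatorial (the axial site clashes with the vinylic C10 methyl) and the C11 arm of the (E)-alkene equatorial relays the C6 configuration to the quaternary C10 and to C9 while C6 becomes the aldehyde carbon, and protonation of the exocyclic enolate anti to the axial methyl groups on C4 and C10 should set H5 trans to the C10 methyl.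

Step 4
Reactants: 8 (1R,2S)-2-[(3R)-5-{[tert-butyl(dimethyl)silyl]oxy}pent-1-en-3-yl]-2,6,6-trimethylcyclohexane-1-carbaldehyde
Product: 9 (1R,2R)-2-[(3S)-5-{[tert-butyl(dimethyl)silyl]oxy}-2-oxopentan-3-yl]-2,6,6-trimethylcyclohexane-1-carbaldehyde
Conditions: PdCl2 (10 mol %), CuCl, O2 (1 atm), DMF/H2O, rt
Reagents that add atoms: water, O
Why: Tsuji–Wacker oxidation, by Markovnikov hydroxypalladation of the monosubstituted C7=C8 alkene and β-hydride elimination, should give the C8 methyl ketone (C7 becomes the methyl group) under near-neutral conditions that leave the aldehyde, the silyl ether and the C5 and C9 centres untouched.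

Step 5
Reactants: 9 (1R,2R)-2-[(3S)-5-{[tert-butyl(dimethyl)silyl]oxy}-2-oxopentan-3-yl]-2,6,6-trimethylcyclohexane-1-carbaldehyde
Product: 10 (1S,4R,4aR,8aR)-1-(2-{[tert-butyl(dimethyl)silyl]oxy}ethyl)-4-hydroxy-5,5,8a-trimethyl-3,4,4a,5,6,7,8,8a-octahydronaphthalen-2(1H)-one
Conditions: NaOMe (0.2 equiv), MeOH, 0 °C to rt; AcOH quench
Reagents that add atoms: none
Why: Methoxide reversibly forms the methyl-ketone enolate (C7=C8–O−), whose carbon C7 adds to the C6 formyl group, and proton transfer gives the β-hydroxy ketone; the closest known reaction type is the intramolecular aldol addition of a 1,5-keto aldehyde, the ring-closing half of a Robinson annulation stopped at the ketol. Ring B is closed in the 6-(enolendo)-exo-trig mode, the only productive one because the C9 and C5 enolates could only give four-membered rings. The new stereocentre C6 is controlled by the chair transition state and by the reversibility of the addition, both of which place the oxygen equatorial, away from the axial methyl groups on C10 and C4, that is cis to H5 and trans to C20. C5, α to the formyl group, can still epimerise before closure and only the epimer with the formyl group trans-diequatorial to the C9 arm leads to the strain-free trans-decalin, so the closure also proof-reads C5, while C9 keeps its equatorial arm. The step needs addition without dehydration or retro-Michael cleavage, which the equatorial C6–O bond (poorly aligned with the enolate π system for E1cB loss), the catalytic base and the low temperature should secure.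

Step 6
Reactants: 10 (1S,4R,4aR,8aR)-1-(2-{[tert-butyl(dimethyl)silyl]oxy}ethyl)-4-hydroxy-5,5,8a-trimethyl-3,4,4a,5,6,7,8,8a-octahydronaphthalen-2(1H)-one
Product: 11 (1S,4R,4aR,8aR)-4-{[tert-butyl(dimethyl)silyl]oxy}-1-(2-{[tert-butyl(dimethyl)silyl]oxy}ethyl)-5,5,8a-trimethyl-3,4,4a,5,6,7,8,8a-octahydronaphthalen-2(1H)-one
Conditions: TBSOTf, 2,6-lutidine, CH2Cl2, −78 °C to −20 °C
Reagents that add atoms: tert-butyldimethylsilyl triflate, CC(C)(C)[Si](C)(C)OS(=O)(=O)C(F)(F)F
Why: O-Silylation with a silyl triflate and a hindered pyridine base at low temperature should cap the hindered equatorial C6 hydroxyl faster than it enolises the ketone, which blocks retro-aldol cleavage in the later basic steps.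

Step 7
Reactants: 11 (1S,4R,4aR,8aR)-4-{[tert-butyl(dimethyl)silyl]oxy}-1-(2-{[tert-butyl(dimethyl)silyl]oxy}ethyl)-5,5,8a-trimethyl-3,4,4a,5,6,7,8,8a-octahydronaphthalen-2(1H)-one
Product: 12 (1S,4R,4aR,8aR)-4-{[tert-butyl(dimethyl)silyl]oxy}-1-(2-hydroxyethyl)-5,5,8a-trimethyl-3,4,4a,5,6,7,8,8a-octahydronaphthalen-2(1H)-one
Conditions: HF·pyridine, pyridine, THF, 0 °C
Reagents that add atoms: none
Why: Buffered fluoride desilylation discriminates on steric grounds, so the primary C12 silyl ether should be cleaved well before the hindered secondary C6 silyl ether.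

Step 8
Reactants: 12 (1S,4R,4aR,8aR)-4-{[tert-butyl(dimethyl)silyl]oxy}-1-(2-hydroxyethyl)-5,5,8a-trimethyl-3,4,4a,5,6,7,8,8a-octahydronaphthalen-2(1H)-one
Product: 13 (1S,4R,4aR,8aR)-4-{[tert-butyl(dimethyl)silyl]oxy}-1-(2-iodoethyl)-5,5,8a-trimethyl-3,4,4a,5,6,7,8,8a-octahydronaphthalen-2(1H)-one
Conditions: I2, PPh3, imidazole, CH2Cl2, 0 °C to rt
Reagents that add atoms: iodine, II
Why: Appel-type iodination converts the primary alcohol into the iodide by SN2 displacement of the alkoxyphosphonium ion without touching the ketone or the silyl ether.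

Step 9
Reactants: 14 methyl 4-hydroxybut-2-ynoate
Product: 15 methyl (2Z)-4-hydroxy-3-iodobut-2-enoate
Conditions: NaI, AcOH, 70 °C
Reagents that add atoms: sodium iodide, [Na+].[I-]
Why: Conjugate addition of iodide to the ynoate followed by protonation anti to iodine (net anti hydroiodination) should give the (Z)-β-iodo enoate, in which the hydroxymethyl group is trans to the ester and therefore cannot lactonise.

Step 10
Reactants: 15 methyl (2Z)-4-hydroxy-3-iodobut-2-enoate
Product: 16 methyl (2Z)-4-{[tert-butyl(dimethyl)silyl]oxy}-3-iodobut-2-enoate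
Conditions: TBSCl, imidazole, CH2Cl2, rt
Reagents that add atoms: tert-butyldimethylsilyl chloride, CC(C)(C)[Si](C)(C)Cl
Why: Standard silylation of the primary allylic alcohol protects it from the organozinc reagent and the amide base used later.

Step 11
Reactants: 13 (1S,4R,4aR,8aR)-4-{[tert-butyl(dimethyl)silyl]oxy}-1-(2-iodoethyl)-5,5,8a-trimethyl-3,4,4a,5,6,7,8,8a-octahydronaphthalen-2(1H)-one; 16 methyl (2Z)-4-{[tert-butyl(dimethyl)silyl]oxy}-3-iodobut-2-enoate
Product: 18 methyl (2E)-3-({[tert-butyl(dimethyl)silyl]oxy}methyl)-5-[(1S,4R,4aR,8aR)-4-{[tert-butyl(dimethyl)silyl]oxy}-5,5,8a-trimethyl-2-oxodecahydronaphthalen-1-yl]pent-2-enoate, via alkylzinc iodide 17 (not isolated)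
Conditions: Zn dust, LiCl, THF, 40 °C; then 16, PdCl2(dppf) (5 mol %), THF, rt
Reagents that add atoms: none
Why: Negishi coupling, in which zinc inserts into the primary C–I bond in the presence of the ketone and the palladium-catalysed sp3–sp2 coupling with the alkenyl iodide proceeds with retention of alkene geometry, should form C12–C13 and fix the ester cis to C12 (13E).

Step 12
Reactants: 18 methyl (2E)-3-({[tert-butyl(dimethyl)silyl]oxy}methyl)-5-[(1S,4R,4aR,8aR)-4-{[tert-butyl(dimethyl)silyl]oxy}-5,5,8a-trimethyl-2-oxodecahydronaphthalen-1-yl]pent-2-enoate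
Product: 20 methyl (2E)-3-({[tert-butyl(dimethyl)silyl]oxy}methyl)-5-[(1S,4S,4aR,8aR)-4-{[tert-butyl(dimethyl)silyl]oxy}-5,5,8a-trimethyl-2-{[(trifluoromethyl)sulfonyl]oxy}-1,4,4a,5,6,7,8,8a-octahydronaphthalen-1-yl]pent-2-enoate, via potassium enolate 19 (not isolated)
Conditions: KN(SiMe3)2 (1.1 equiv), THF, −78 °C; then PhNTf2, −78 °C to −40 °C
Reagents that add atoms: N-phenylbis(trifluoromethanesulfonimide), O=S(=O)(N(c1ccccc1)S(=O)(=O)C(F)(F)F)C(F)(F)F
Why: Kinetic enolisation with a bulky amide base at −78 °C should take the ketone α-proton at the C7 methylene rather than at the hindered tertiary C9 or at the much less acidic γ-positions of the enoate, the equatorial C6 silyloxy group being poorly aligned for β-elimination, and O-sulfonylation fixes the C7=C8 double bond as the enol triflate (the change of the C6 descriptor is only a change of priorities).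

Step 13
Reactants: 20 methyl (2E)-3-({[tert-butyl(dimethyl)silyl]oxy}methyl)-5-[(1S,4S,4aR,8aR)-4-{[tert-butyl(dimethyl)silyl]oxy}-5,5,8a-trimethyl-2-{[(trifluoromethyl)sulfonyl]oxy}-1,4,4a,5,6,7,8,8a-octahydronaphthalen-1-yl]pent-2-enoate
Product: 21 methyl (2E)-3-({[tert-butyl(dimethyl)silyl]oxy}methyl)-5-[(1S,4R,4aR,8aS)-4-{[tert-butyl(dimethyl)silyl]oxy}-2-formyl-5,5,8a-trimethyl-1,4,4a,5,6,7,8,8a-octahydronaphthalen-1-yl]pent-2-enoate
Conditions: Pd(PPh3)4 (5 mol %), CO (1 atm), Bu3SnH (slow addition), LiCl, THF, 50 °C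
Reagents that add atoms: carbon monoxide, [C-]#[O+]
Why: Palladium-catalysed reductive carbonylation (formylation) of an enol triflate, by oxidative addition to zerovalent palladium, CO insertion and hydride transfer from the tin hydride added slowly so that carbonylation outruns direct reduction, should give the C17 aldehyde conjugated with C7=C8 without moving the double bond.

Step 14
Reactants: 21 methyl (2E)-3-({[tert-butyl(dimethyl)silyl]oxy}methyl)-5-[(1S,4R,4aR,8aS)-4-{[tert-butyl(dimethyl)silyl]oxy}-2-formyl-5,5,8a-trimethyl-1,4,4a,5,6,7,8,8a-octahydronaphthalen-1-yl]pent-2-enoate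
Product: 22 methyl (2E)-5-[(1S,4R,4aR,8aS)-2-formyl-4-hydroxy-5,5,8a-trimethyl-1,4,4a,5,6,7,8,8a-octahydronaphthalen-1-yl]-3-(hydroxymethyl)pent-2-enoate
Conditions: HF·pyridine (excess), THF, 0 °C to rt
Reagents that add atoms: none
Why: Acidic fluoride removes both silyl ethers without base, so the enal, the enoate geometry and the allylic C6 alcohol should survive.

Step 15
Reactants: 22 methyl (2E)-5-[(1S,4R,4aR,8aS)-2-formyl-4-hydroxy-5,5,8a-trimethyl-1,4,4a,5,6,7,8,8a-octahydronaphthalen-1-yl]-3-(hydroxymethyl)pent-2-enoate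
Product: 23 methyl (2E)-3-[(formyloxy)methyl]-5-[(1S,4R,4aR,8aS)-2-formyl-4-hydroxy-5,5,8a-trimethyl-1,4,4a,5,6,7,8,8a-octahydronaphthalen-1-yl]pent-2-enoate (CNP0134813.1)
Conditions: 2,2,2-trifluoroethyl formate (5 equiv), THF, rt
Reagents that add atoms: 2,2,2-trifluoroethyl formate, O=COCC(F)(F)F
Why: Transesterification-type formylation with 2,2,2-trifluoroethyl formate is strongly rate-selective for primary over hindered secondary alcohols, so only the C16 hydroxyl should be formylated.

**Compound list**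

1 | β-cyclocitral | CC1=C(C=O)C(C)(C)CCC1 | starting material
2 | bis(isopinocampheyl)borinate ester of 3 | C=CC[C@@H](OB([C@H]1C[C@H]2C[C@@H]([C@@H]1C)C2(C)C)[C@H]1C[C@H]2C[C@@H]([C@@H]1C)C2(C)C)C1=C(C)CCCC1(C)C | intermediate
3 | (1R)-1-(2,6,6-trimethylcyclohex-1-en-1-yl)but-3-en-1-ol | C=CC[C@@H](O)C1=C(C)CCCC1(C)C | intermediate
4 | tert-butyl(but-3-en-1-yloxy)dimethylsilane | C=CCCO[Si](C)(C)C(C)(C)C | starting material
5 | (1R,3E)-6-{[tert-butyl(dimethyl)silyl]oxy}-1-(2,6,6-trimethylcyclohex-1-en-1-yl)hex-3-en-1-ol | CC(C)(C)[Si](C)(C)OCC/C=C/C[C@@H](O)C1=C(C)CCCC1(C)C | intermediate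
6 | potassium alkoxide of 5 | CC(C)(C)[Si](C)(C)OCC/C=C/C[C@@H]([O-])C1=C(C)CCCC1(C)C.[K+] | intermediate
7 | potassium enolate of 8 (oxygen cis to C4) | CC(C)(C)[Si](C)(C)OCC[C@H](C=C)[C@]1(C)CCCC(C)(C)/C1=C\[O-].[K+] | intermediate
8 | (1R,2S)-2-[(3R)-5-{[tert-butyl(dimethyl)silyl]oxy}pent-1-en-3-yl]-2,6,6-trimethylcyclohexane-1-carbaldehyde | CC(C)(C)[Si](C)(C)OCC[C@H](C=C)[C@]1(C)CCCC(C)(C)[C@H]1C=O | intermediate
9 | (1R,2R)-2-[(3S)-5-{[tert-butyl(dimethyl)silyl]oxy}-2-oxopentan-3-yl]-2,6,6-trimethylcyclohexane-1-carbaldehyde | CC(C)(C)[Si](C)(C)OCC[C@H](C(C)=O)[C@]1(C)CCCC(C)(C)[C@H]1C=O | intermediate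
10 | (1S,4R,4aR,8aR)-1-(2-{[tert-butyl(dimethyl)silyl]oxy}ethyl)-4-hydroxy-5,5,8a-trimethyl-3,4,4a,5,6,7,8,8a-octahydronaphthalen-2(1H)-one | CC(C)(C)[Si](C)(C)OCC[C@@H]1C(=O)C[C@@H](O)[C@@H]2C(C)(C)CCC[C@@]12C | intermediate
11 | (1S,4R,4aR,8aR)-4-{[tert-butyl(dimethyl)silyl]oxy}-1-(2-{[tert-butyl(dimethyl)silyl]oxy}ethyl)-5,5,8a-trimethyl-3,4,4a,5,6,7,8,8a-octahydronaphthalen-2(1H)-one | CC(C)(C)[Si](C)(C)OCC[C@@H]1C(=O)C[C@@H](O[Si](C)(C)C(C)(C)C)[C@@H]2C(C)(C)CCC[C@@]12C | intermediate
12 | (1S,4R,4aR,8aR)-4-{[tert-butyl(dimethyl)silyl]oxy}-1-(2-hydroxyethyl)-5,5,8a-trimethyl-3,4,4a,5,6,7,8,8a-octahydronaphthalen-2(1H)-one | OCC[C@@H]1C(=O)C[C@@H](O[Si](C)(C)C(C)(C)C)[C@@H]2C(C)(C)CCC[C@@]12C | intermediate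
13 | (1S,4R,4aR,8aR)-4-{[tert-butyl(dimethyl)silyl]oxy}-1-(2-iodoethyl)-5,5,8a-trimethyl-3,4,4a,5,6,7,8,8a-octahydronaphthalen-2(1H)-one | ICC[C@@H]1C(=O)C[C@@H](O[Si](C)(C)C(C)(C)C)[C@@H]2C(C)(C)CCC[C@@]12C | intermediate
14 | methyl 4-hydroxybut-2-ynoate | COC(=O)C#CCO | starting material
15 | methyl (2Z)-4-hydroxy-3-iodobut-2-enoate | COC(=O)/C=C(\I)CO | intermediate
16 | methyl (2Z)-4-{[tert-butyl(dimethyl)silyl]oxy}-3-iodobut-2-enoate | COC(=O)/C=C(\I)CO[Si](C)(C)C(C)(C)C | intermediate
17 | alkylzinc iodide from 13 | I[Zn]CC[C@@H]1C(=O)C[C@@H](O[Si](C)(C)C(C)(C)C)[C@@H]2C(C)(C)CCC[C@@]12C | intermediate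
18 | methyl (2E)-3-({[tert-butyl(dimethyl)silyl]oxy}methyl)-5-[(1S,4R,4aR,8aR)-4-{[tert-butyl(dimethyl)silyl]oxy}-5,5,8a-trimethyl-2-oxodecahydronaphthalen-1-yl]pent-2-enoate | COC(=O)/C=C(\CC[C@@H]1C(=O)C[C@@H](O[Si](C)(C)C(C)(C)C)[C@@H]2C(C)(C)CCC[C@@]12C)CO[Si](C)(C)C(C)(C)C | intermediate
19 | potassium C7=C8 enolate of 18 | COC(=O)/C=C(\CC[C@@H]1C([O-])=C[C@@H](O[Si](C)(C)C(C)(C)C)[C@@H]2C(C)(C)CCC[C@@]12C)CO[Si](C)(C)C(C)(C)C.[K+] | intermediate
20 | methyl (2E)-3-({[tert-butyl(dimethyl)silyl]oxy}methyl)-5-[(1S,4S,4aR,8aR)-4-{[tert-butyl(dimethyl)silyl]oxy}-5,5,8a-trimethyl-2-{[(trifluoromethyl)sulfonyl]oxy}-1,4,4a,5,6,7,8,8a-octahydronaphthalen-1-yl]pent-2-enoate | COC(=O)/C=C(\CC[C@@H]1C(OS(=O)(=O)C(F)(F)F)=C[C@@H](O[Si](C)(C)C(C)(C)C)[C@@H]2C(C)(C)CCC[C@@]12C)CO[Si](C)(C)C(C)(C)C | intermediate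
21 | methyl (2E)-3-({[tert-butyl(dimethyl)silyl]oxy}methyl)-5-[(1S,4R,4aR,8aS)-4-{[tert-butyl(dimethyl)silyl]oxy}-2-formyl-5,5,8a-trimethyl-1,4,4a,5,6,7,8,8a-octahydronaphthalen-1-yl]pent-2-enoate | COC(=O)/C=C(\CC[C@@H]1C(C=O)=C[C@@H](O[Si](C)(C)C(C)(C)C)[C@@H]2C(C)(C)CCC[C@@]12C)CO[Si](C)(C)C(C)(C)C | intermediate
22 | methyl (2E)-5-[(1S,4R,4aR,8aS)-2-formyl-4-hydroxy-5,5,8a-trimethyl-1,4,4a,5,6,7,8,8a-octahydronaphthalen-1-yl]-3-(hydroxymethyl)pent-2-enoate | COC(=O)/C=C(\CC[C@@H]1C(C=O)=C[C@@H](O)[C@@H]2C(C)(C)CCC[C@@]12C)CO | intermediate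
23 | methyl (2E)-3-[(formyloxy)methyl]-5-[(1S,4R,4aR,8aS)-2-formyl-4-hydroxy-5,5,8a-trimethyl-1,4,4a,5,6,7,8,8a-octahydronaphthalen-1-yl]pent-2-enoate | COC(=O)/C=C(\CC[C@@H]1C(C=O)=C[C@@H](O)[C@@H]2C(C)(C)CCC[C@@]12C)COC=O | target

**Step count and risks**

Total step count: 15. Longest linear sequence: 13 (steps 1–8 and 11–15); steps 9 and 10 make the side-chain fragment 16.

Steps most likely to fail:

1. Step 3 (anionic oxy-Cope). The rearrangement has to create the quaternary C10 at a tetrasubstituted alkene and may therefore be slow. The naked alkoxide could then fragment by retro-allylation back to 1, or react through the second chair with an axial oxyanion, which would erode the enantiomeric purity carried from C6. The fallback sets out from 5 and comes back at 8. Alcohol 5 is silylated (Me3SiCl, imidazole, CH2Cl2) to the trimethylsilyl ether F1. This is heated neat in a base-washed sealed tube (about 200 °C), so that a neutral siloxy-Cope rearrangement, which has no alkoxide to fragment, gives the silyl enol ether F2 through the same chair. Buffered methanolysis (K2CO3, MeOH, −20 °C) then releases aldehyde 8.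

2. Step 5 (aldol ring closure). The basic medium may carry the ketol on to the C6=C7 enone by loss of water, or cleave the 1,5-dicarbonyl compound by retro-Michael loss of the C9 enolate before the ring closes. The fallback sets out from 9 and comes back at 10, and it forms the same C6–C7 bond without any free alkoxide or enolate. Keto aldehyde 9 is treated with Me3SiOTf and iPr2NEt (CH2Cl2, −78 °C) to form the methyl-ketone enol silane F3. In the same flask F3 adds to the silyl-triflate-activated aldehyde (intramolecular Mukaiyama aldol, open transition state with the oxygen equatorial) to give the O-trimethylsilyl ketol F4. Citric acid in MeOH at 0 °C frees ketol 10.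

3. Step 12 (enol triflate in the presence of the enoate). Proton abstraction at the γ-positions of the enoate (C12, C16), or attack of the amide base on the methyl ester, may compete with deprotonation at C7 and consume 18 or scramble the C13=C14 geometry. The fallback sets out from 11 and comes back at 21; it brings in C17 by a different reaction before any ester is present. Ketone 11 is condensed with 2,4,6-triisopropylbenzenesulfonyl hydrazide (THF, rt) to the hydrazone F5. n-BuLi (2.2 equiv, THF, −78 °C to 0 °C) converts F5 by a Shapiro reaction, with deprotonation on the C7 methylene side, into the C8 vinyllithium F6, which is trapped with DMF to give the enal F7. Buffered HF·pyridine frees the primary alcohol F8, and I2/PPh3/imidazole gives the iodide F9. Zinc insertion (Zn, LiCl, THF) gives the alkylzinc iodide F10, which is inert to the enal at rt, and coupling with 16 under PdCl2(dppf) catalysis gives 21.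

**Further compounds**

F1 | step 3 | trimethylsilyl ether of 5 | CC(C)(C)[Si](C)(C)OCC/C=C/C[C@@H](O[Si](C)(C)C)C1=C(C)CCCC1(C)C
F2 | step 3 | trimethylsilyl enol ether of 8 | CC(C)(C)[Si](C)(C)OCC[C@H](C=C)[C@]1(C)CCCC(C)(C)/C1=C\O[Si](C)(C)C
F3 | step 5 | methyl-ketone trimethylsilyl enol ether of 9 | CC(C)(C)[Si](C)(C)OCC[C@H](C(=C)O[Si](C)(C)C)[C@]1(C)CCCC(C)(C)[C@H]1C=O
F4 | step 5 | O-trimethylsilyl ether of ketol 10 | CC(C)(C)[Si](C)(C)OCC[C@@H]1C(=O)C[C@@H](O[Si](C)(C)C)[C@@H]2C(C)(C)CCC[C@@]12C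
F5 | step 12 | 2,4,6-triisopropylbenzenesulfonyl hydrazone of 11 | CC(C)(C)[Si](C)(C)OCC[C@@H]1C(=NNS(=O)(=O)c3c(C(C)C)cc(C(C)C)cc3C(C)C)C[C@@H](O[Si](C)(C)C(C)(C)C)[C@@H]2C(C)(C)CCC[C@@]12C
F6 | step 12 | C8 vinyllithium from F5 | CC(C)(C)[Si](C)(C)OCC[C@@H]1C([Li])=C[C@@H](O[Si](C)(C)C(C)(C)C)[C@@H]2C(C)(C)CCC[C@@]12C
F7 | step 12 | (1S,4R,4aR,8aS)-4-{[tert-butyl(dimethyl)silyl]oxy}-1-(2-{[tert-butyl(dimethyl)silyl]oxy}ethyl)-5,5,8a-trimethyl-1,4,4a,5,6,7,8,8a-octahydronaphthalene-2-carbaldehyde | CC(C)(C)[Si](C)(C)OCC[C@@H]1C(C=O)=C[C@@H](O[Si](C)(C)C(C)(C)C)[C@@H]2C(C)(C)CCC[C@@]12C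
F8 | step 12 | (1S,4R,4aR,8aS)-4-{[tert-butyl(dimethyl)silyl]oxy}-1-(2-hydroxyethyl)-5,5,8a-trimethyl-1,4,4a,5,6,7,8,8a-octahydronaphthalene-2-carbaldehyde | OCC[C@@H]1C(C=O)=C[C@@H](O[Si](C)(C)C(C)(C)C)[C@@H]2C(C)(C)CCC[C@@]12C
F9 | step 12 | (1S,4R,4aR,8aS)-4-{[tert-butyl(dimethyl)silyl]oxy}-1-(2-iodoethyl)-5,5,8a-trimethyl-1,4,4a,5,6,7,8,8a-octahydronaphthalene-2-carbaldehyde | ICC[C@@H]1C(C=O)=C[C@@H](O[Si](C)(C)C(C)(C)C)[C@@H]2C(C)(C)CCC[C@@]12C
F10 | step 12 | alkylzinc iodide from F9 | I[Zn]CC[C@@H]1C(C=O)=C[C@@H](O[Si](C)(C)C(C)(C)C)[C@@H]2C(C)(C)CCC[C@@]12C
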